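**Retrosynthetic overview**
1. Target 21 ⇒ dioxane vinyl iodide 17 + alkenylboronate 20 (Suzuki–Miyaura at C9–C10). The diene is added last because it would not survive the radical oxygenation.
2. 17 ⇒ acyclic iodo-triene ester 14 + O2. Cobalt-hydride H-atom transfer and O2 capture at C6, then peroxy-Michael addition to C3 in the same flask, close the only ring (the 1,2-dioxane) and create C6 and C3.
3. 14 ⇒ alcohol 12 (oxidation/Wittig) ⇒ vinyl bromide 9 + allylic bromide 4 (copper-catalysed allylation).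
4. 9 ⇒ Evans alkylation of 5 with 6 (sets C4); 4 ⇒ propargyl alcohol 1 (carboalumination); 20 ⇒ 18 + 19 (cross-metathesis).

Assumption: the dioxane is taken to arise in nature from a C6 tertiary hydroperoxide of an acyclic polyketide 2-enoate (O2 captured at C6) that adds in conjugate fashion to C3.

Numbering in the text: C1 = ester carbon; C3, C4, C6 = dioxane carbons 3, 4, 6; C7–C12 = side chain (C12 = benzylic CH2). Target descriptors: 3S, 4R, 6R.

**Route**

Step 1
Reactants: 1 prop-2-yn-1-ol
Product: 3 (2E)-3-iodo-2-methylprop-2-en-1-ol, via alkenylalane 2 (not isolated)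
Conditions: AlMe3 (3 equiv), Cp2ZrCl2 (0.25 equiv), CH2Cl2, 0 °C → rt; then I2, THF, −30 → 0 °C
Reagents that add atoms: trimethylaluminium, C[Al](C)C; iodine, II
Why: Negishi zirconium-catalysed carboalumination adds Me and Al syn across the alkyne with methyl on the internal carbon, and iodinolysis of the C–Al bond with retention fixes the (E)-iodoalkene.

Step 2
Reactants: 3 (2E)-3-iodo-2-methylprop-2-en-1-ol
Product: 4 (1E)-3-bromo-1-iodo-2-methylprop-1-ene
Conditions: PBr3 (0.4 equiv), Et2O, 0 °C
Reagents that add atoms: phosphorus tribromide, BrP(Br)Br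
Why: SN2 bromination of the primary allylic alcohol leaves the vinyl iodide and the alkene geometry untouched.

Step 3
Reactants: 5 (4S)-4-benzyl-3-propanoyl-1,3-oxazolidin-2-one; 6 2,3-dibromoprop-1-ene
Product: 8 (4S)-4-benzyl-3-[(2R)-4-bromo-2-methylpent-4-enoyl]-1,3-oxazolidin-2-one, via sodium enolate 7 (not isolated)
Conditions: NaHMDS, THF, −78 °C; then 6 (3 equiv), −78 → −45 °C
Reagents that add atoms: none
Why: Evans asymmetric alkylation, in which the chelated (Z)-sodium enolate is attacked by the allylic bromide on the face away from the benzyl group, sets the future C4 as R (dr above 95:5 expected, minor isomer removed by chromatography).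

Step 4
Reactants: 8 (4S)-4-benzyl-3-[(2R)-4-bromo-2-methylpent-4-enoyl]-1,3-oxazolidin-2-one
Product: 9 (2R)-4-bromo-2-methylpent-4-en-1-ol
Conditions: LiBH4, MeOH (1.1 equiv), Et2O, 0 °C
Reagents that add atoms: none
Why: Reductive cleavage of the Evans auxiliary with LiBH4 gives the primary alcohol without epimerising the α-methyl centre and does not touch the vinyl bromide.

Step 5
Reactants: 9 (2R)-4-bromo-2-methylpent-4-en-1-ol; 4 (1E)-3-bromo-1-iodo-2-methylprop-1-ene
Product: 12 (2R,6E)-7-iodo-2,6-dimethyl-4-methylidenehept-6-en-1-ol, via dilithio alkoxide 10 (not isolated), via alkenylmagnesium bromide 11 (not isolated)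
Conditions: t-BuLi (3.1 equiv), Et2O, −78 °C; MgBr2·OEt2, −78 → −40 °C; Li2CuCl4 (5 mol%), then 4 (1.2 equiv), −40 → 0 °C
Reagents that add atoms: none
Why: Bromine–lithium exchange and transmetalation give an alkenyl Grignard reagent that undergoes Kochi-type copper-catalysed SN2 allylation by the primary allylic bromide of 4 (faster than any exchange at its vinyl iodide), building the skipped diene remote from the stereocentre.

Step 6
Reactants: 12 (2R,6E)-7-iodo-2,6-dimethyl-4-methylidenehept-6-en-1-ol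
Product: 14 methyl (2E,4R,8E)-9-iodo-4,8-dimethyl-6-methylidenenona-2,8-dienoate, via aldehyde 13 (not isolated)
Conditions: Dess–Martin periodinane, CH2Cl2, 0 °C → rt; then Ph3P=CHCO2Me (2.5 equiv), rt
Reagents that add atoms: methyl (triphenylphosphoranylidene)acetate, COC(=O)C=P(c1ccccc1)(c1ccccc1)c1ccccc1
Why: Dess–Martin oxidation followed in the same flask by a Wittig reaction with the stabilised ylide gives the (E)-enoate before the α-methyl aldehyde can epimerise.

Step 7
Reactants: 14 methyl (2E,4R,8E)-9-iodo-4,8-dimethyl-6-methylidenenona-2,8-dienoate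
Product: 17 methyl 2-[(3S,4R,6R)-6-[(2E)-3-iodo-2-methylprop-2-en-1-yl]-4,6-dimethyl-1,2-dioxan-3-yl]acetate, via triethylsilyl peroxide 15 (not isolated), via tertiary hydroperoxide 16 (not isolated)
Conditions: Co(thd)2 (10 mol%; thd = 2,2,6,6-tetramethylheptane-3,5-dionate), O2 (1 atm), Et3SiH (2 equiv), ClCH2CH2Cl, rt; then TBAF (1.2 equiv), THF, 0 °C
Reagents that add atoms: dioxygen, O=O
Why: Mukaiyama–Isayama hydroperoxysilylation (cobalt-hydride hydrogen-atom transfer to the 1,1-disubstituted alkene, which reacts faster than the enoate and the iodoalkene, then O2 capture of the tertiary C6 radical) followed by fluoride-triggered 6-exo intramolecular peroxy-Michael addition closes the dioxane with C3 trans to the C4 methyl through a chair with enoate arm and methyl equatorial (reversible addition, thermodynamic product), whereas C6 is created without facial bias (about 1:1) and 17 is separated from its C6 epimer by chromatography.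

Step 8
Reactants: 18 prop-2-en-1-ylbenzene; 19 4,4,5,5-tetramethyl-2-(prop-1-en-2-yl)-1,3,2-dioxaborolane
Product: 20 4,4,5,5-tetramethyl-2-[(2Z)-4-phenylbut-2-en-2-yl]-1,3,2-dioxaborolane
Conditions: second-generation Grubbs catalyst RuCl2(=CHPh)(PCy3)(H2IMes) (5 mol%), CH2Cl2, 40 °C
Reagents that add atoms: none
Why: Olefin cross-metathesis of a terminal alkene with the isopropenylboronate gives the trisubstituted alkenylboronate with the benzyl-bearing carbon trans to boron (the less hindered isomer, Z by the priority rules), driven by loss of ethene.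

Step 9
Reactants: 17 methyl 2-[(3S,4R,6R)-6-[(2E)-3-iodo-2-methylprop-2-en-1-yl]-4,6-dimethyl-1,2-dioxan-3-yl]acetate; 20 4,4,5,5-tetramethyl-2-[(2Z)-4-phenylbut-2-en-2-yl]-1,3,2-dioxaborolane
Product: 21 methyl 2-[(3S,4R,6R)-6-[(2E,4E)-2,4-dimethyl-6-phenylhexa-2,4-dien-1-yl]-4,6-dimethyl-1,2-dioxan-3-yl]acetate
Conditions: Pd(dppf)Cl2 (5 mol%), AsPh3 (10 mol%), Cs2CO3 (2 equiv), DMF/THF/H2O, rt
Reagents that add atoms: none
Why: Suzuki–Miyaura coupling joins the two alkenyl partners with retention of both double-bond geometries at room temperature under mild carbonate base, conditions a dialkyl peroxide and the methyl ester should tolerate, and no stereocentre is touched.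

**Compound list**
1 | prop-2-yn-1-ol | C#CCO | starting material
2 | [(1E)-3-[(dimethylalumanyl)oxy]-2-methylprop-1-en-1-yl](dimethyl)alumane | C[Al](C)OC/C(C)=C/[Al](C)C | intermediate (not isolated)
3 | (2E)-3-iodo-2-methylprop-2-en-1-ol | OC/C(C)=C/I | intermediate
4 | (1E)-3-bromo-1-iodo-2-methylprop-1-ene | BrC/C(C)=C/I | intermediate
5 | (4S)-4-benzyl-3-propanoyl-1,3-oxazolidin-2-one | CCC(=O)N1[C@@H](Cc2ccccc2)COC1=O | starting material
6 | 2,3-dibromoprop-1-ene | C=C(Br)CBr | starting material
7 | sodium (Z)-enolate of 5 | C/C=C(\O[Na])N1[C@@H](Cc2ccccc2)COC1=O | intermediate (not isolated)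
8 | (4S)-4-benzyl-3-[(2R)-4-bromo-2-methylpent-4-enoyl]-1,3-oxazolidin-2-one | C=C(Br)C[C@@H](C)C(=O)N1[C@@H](Cc2ccccc2)COC1=O | intermediate
9 | (2R)-4-bromo-2-methylpent-4-en-1-ol | C=C(Br)C[C@@H](C)CO | intermediate
10 | lithium (2R)-4-lithio-2-methylpent-4-en-1-olate | C=C([Li])C[C@@H](C)CO[Li] | intermediate (not isolated)
11 | bromomagnesium (2R)-4-(bromomagnesio)-2-methylpent-4-en-1-olate | C=C([Mg]Br)C[C@@H](C)CO[Mg]Br | intermediate (not isolated)
12 | (2R,6E)-7-iodo-2,6-dimethyl-4-methylidenehept-6-en-1-ol | C=C(C/C(C)=C/I)C[C@@H](C)CO | intermediate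
13 | (2R,6E)-7-iodo-2,6-dimethyl-4-methylidenehept-6-enal | C=C(C/C(C)=C/I)C[C@@H](C)C=O | intermediate (not isolated)
14 | methyl (2E,4R,8E)-9-iodo-4,8-dimethyl-6-methylidenenona-2,8-dienoate | COC(=O)/C=C/[C@H](C)CC(=C)C/C(C)=C/I | intermediate
15 | methyl (2E,4R,6R,8E)-9-iodo-4,6,8-trimethyl-6-[(triethylsilyl)peroxy]nona-2,8-dienoate | COC(=O)/C=C/[C@H](C)C[C@](C)(C/C(C)=C/I)OO[Si](CC)(CC)CC | intermediate (not isolated)
16 | methyl (2E,4R,6R,8E)-6-hydroperoxy-9-iodo-4,6,8-trimethylnona-2,8-dienoate | COC(=O)/C=C/[C@H](C)C[C@](C)(C/C(C)=C/I)OO | intermediate (not isolated)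
17 | methyl 2-[(3S,4R,6R)-6-[(2E)-3-iodo-2-methylprop-2-en-1-yl]-4,6-dimethyl-1,2-dioxan-3-yl]acetate | COC(=O)C[C@@H]1OO[C@@](C)(C/C(C)=C/I)C[C@H]1C | intermediate
18 | prop-2-en-1-ylbenzene (allylbenzene) | C=CCc1ccccc1 | starting material
19 | 4,4,5,5-tetramethyl-2-(prop-1-en-2-yl)-1,3,2-dioxaborolane | CC(=C)B1OC(C)(C)C(C)(C)O1 | starting material
20 | 4,4,5,5-tetramethyl-2-[(2Z)-4-phenylbut-2-en-2-yl]-1,3,2-dioxaborolane | CC1(C)OB(OC1(C)C)/C(C)=C/Cc1ccccc1 | intermediate
21 | methyl 2-[(3S,4R,6R)-6-[(2E,4E)-2,4-dimethyl-6-phenylhexa-2,4-dien-1-yl]-4,6-dimethyl-1,2-dioxan-3-yl]acetate | COC(=O)C[C@@H]1OO[C@@](C)(C/C(C)=C/C(C)=C/Cc2ccccc2)C[C@H]1C | target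

**Step count and risks**

Total step count: 9. Longest linear sequence: 6 (steps 3, 4, 5, 6, 7, 9; the branch through steps 1, 2, 5, 6, 7, 9 is also 6).

The three steps most likely to fail:

Step 7 (one-flask oxygenation and ring closure). The hydrogen-atom transfer may not discriminate cleanly between the three alkenes of 14, the silyl peroxide may not survive the fluoride stage, and C6 is formed without control, so at best about half of the material is 17. The fallback sets out from 14 and replaces radical O2 capture by a polar perhydrolysis. Markovnikov oxymercuration of the 1,1-disubstituted alkene (Hg(OAc)2, THF/H2O) gives methyl (2E,4R,8E)-6-[(acetoxymercurio)methyl]-6-hydroxy-9-iodo-4,8-dimethylnona-2,8-dienoate F1, and NaBH4 demercuration gives methyl (2E,4R,8E)-6-hydroxy-9-iodo-4,6,8-trimethylnona-2,8-dienoate F2 as both C6 epimers. SN1 exchange of the tertiary hydroxyl with 50% H2O2 and catalytic H2SO4 then gives the hydroperoxide 16 together with its C6 epimer. Et2NH in CF3CH2OH closes it, and the route is rejoined at 17 after the same chromatographic separation.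

Step 5 (alkenyl-metal allylation on the hydroxy vinyl bromide). Exchange on the alkoxide may be incomplete, and iodine–metal exchange or SN2' attack on 4 may compete. The fallback sets out from 5, brings in the iodoalkene last and does not use 4. Evans alkylation of 5 with 3-chloro-2-(chloromethyl)prop-1-ene (NaHMDS, THF, −78 °C) gives (4S)-4-benzyl-3-[(2R)-4-(chloromethyl)-2-methylpent-4-enoyl]-1,3-oxazolidin-2-one F3. LiBH4 gives (2R)-4-(chloromethyl)-2-methylpent-4-en-1-ol F4. Ethynylmagnesium bromide with catalytic CuCl displaces the allylic chloride (SN2 and SN2' give the same product here) to give (2R)-2-methyl-4-methylidenehept-6-yn-1-ol F5. Negishi carboalumination (AlMe3, Cp2ZrCl2) through the alkenylalane [(1E,6R)-7-[(dimethylalumanyl)oxy]-2,6-dimethyl-4-methylidenehept-1-en-1-yl](dimethyl)alumane F6, then I2, returns to the route at 12.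

Step 9 (Suzuki coupling of a hindered alkenylboronate in the presence of the peroxide and under aqueous base). The fallback sets out from 20 and uses a base-free Negishi coupling. I2/NaOH converts the boronate with retention into [(2E)-3-iodobut-2-en-1-yl]benzene F7. t-BuLi (Et2O, −78 °C) gives [(2Z)-4-phenylbut-2-en-2-yl]lithium F8, and ZnCl2 gives chloro[(2E)-4-phenylbut-2-en-2-yl]zinc F9. F9 is coupled with 17 (Pd2(dba)3, tri(2-furyl)phosphine, THF, rt) to reach 21.

Further compounds
F1 | step 7 | methyl (2E,4R,8E)-6-[(acetoxymercurio)methyl]-6-hydroxy-9-iodo-4,8-dimethylnona-2,8-dienoate (both C6 epimers) | COC(=O)/C=C/[C@H](C)CC(O)(C[Hg]OC(C)=O)C/C(C)=C/I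
F2 | step 7 | methyl (2E,4R,8E)-6-hydroxy-9-iodo-4,6,8-trimethylnona-2,8-dienoate (both C6 epimers) | COC(=O)/C=C/[C@H](C)CC(C)(O)C/C(C)=C/I
F3 | step 5 | (4S)-4-benzyl-3-[(2R)-4-(chloromethyl)-2-methylpent-4-enoyl]-1,3-oxazolidin-2-one | C=C(CCl)C[C@@H](C)C(=O)N1[C@@H](Cc2ccccc2)COC1=O
F4 | step 5 | (2R)-4-(chloromethyl)-2-methylpent-4-en-1-ol | C=C(CCl)C[C@@H](C)CO
F5 | step 5 | (2R)-2-methyl-4-methylidenehept-6-yn-1-ol | C#CCC(=C)C[C@@H](C)CO
F6 | step 5 | [(1E,6R)-7-[(dimethylalumanyl)oxy]-2,6-dimethyl-4-methylidenehept-1-en-1-yl](dimethyl)alumane | C=C(C/C(C)=C/[Al](C)C)C[C@@H](C)CO[Al](C)C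
F7 | step 9 | [(2E)-3-iodobut-2-en-1-yl]benzene | I/C(C)=C/Cc1ccccc1
F8 | step 9 | [(2Z)-4-phenylbut-2-en-2-yl]lithium | [Li]/C(C)=C/Cc1ccccc1
F9 | step 9 | chloro[(2E)-4-phenylbut-2-en-2-yl]zinc | Cl[Zn]/C(C)=C/Cc1ccccc1
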